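**Plan**

1. Numbering used throughout: C1 = quaternary ring-fusion carbon (CH3), C2–C3 = cyclopentane CH2–CH2, C4 = C(OH)(iPr), C5 = ring-fusion CH, C6 = CH–O(aroyl), C7 = CH2, C8(CH3)=C9, C10 = CH–O(tigloyl); β = face of the C1 methyl group.
2. Retrosynthetic cuts: both ester C–O bonds; C8=C9 (ring-closing metathesis); C6–C7 (2-methylallyl addition to a C6 aldehyde); C3–C4 (samarium Barbier closure of the cyclopentane); C4–C5 (aldol); C1–CH3 and C1–C2 (two cuprate additions to a butenolide).
3. Forward order: (S)-5-(hydroxymethyl)furan-2(5H)-one supplies C6, C5, C1, C10 and C9 as a γ-lactone; the cyclopentane is closed on it at C3–C4; the lactone is opened; the cycloheptene is closed at C8=C9; the two esters come last.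
4. Enabling feature: C4–OH is 1,3 to the C6 oxygen through C5, and the C6 and C10 oxygens are cis on the seven-membered ring. C6 can therefore be held as the carbonyl of a γ-lactone ring O–C10–C1–C5–C6, whose α-carbon C5 carries the C4 isobutyryl ketone (a chelating β-keto lactone) while C1 carries the C2–C3 iodoethyl arm.
5. Stereochemistry: C10 from the starting butenolide; C1 by cuprate addition anti to the C10 substituent; C5 and C4 in the key step (cis-fused bicycle, samarium chelate); C6 by chelation-controlled Grignard addition; the E alkene from tiglic acid.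

Key step: step 8

Remark on the chemistry: the carbinol carbon C4 of 11–13 is expected as an epimer mixture that converges in step 7, and C5 of 14 is taken to equilibrate through the enol of the α-acyl lactone; these centres are left open in the SMILES.

**Route**

Step 1
Reactants: 1 (S)-5-(hydroxymethyl)furan-2(5H)-one
Product: 2 silyl-protected butenolide
Conditions: t-BuPh2SiCl, imidazole, CH2Cl2, 0 °C to rt
Reagents that add atoms: tert-butyldiphenylsilyl chloride, CC(C)(C)[Si](Cl)(c1ccccc1)c1ccccc1
Why: Imidazole-promoted silylation of the primary alcohol masks C9–OH and gives the bulky group that later shields one lactone face, without touching the stereocentre.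

Step 2
Reactants: 2 silyl-protected butenolide; 3 allylmagnesium bromide
Product: 5 trans allyl lactone, via silyl ketene acetal 4 (not isolated)
Conditions: 3, CuBr·SMe2 (cat.), Me3SiCl, THF, −78 °C; then H2O
Reagents that add atoms: none
Why: Copper-catalysed conjugate (Michael-type) addition of the Grignard reagent, accelerated by Me3SiCl, should occur anti to the C10 silyloxymethyl group; the new C1 centre is transient and is erased in step 3.

Step 3
Reactants: 5 trans allyl lactone
Product: 7 β-allyl butenolide, via phenylselanyl lactone 6 (not isolated)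
Conditions: LiN(iPr)2, THF, −78 °C; PhSeBr; then H2O2, pyridine, CH2Cl2, 0 °C
Reagents that add atoms: none
Why: α-Selenenylation of the lactone enolate followed by selenoxide syn-elimination should regenerate the C1=C5 double bond, now with the future C2–C3 arm on C1.

Step 4
Reactants: 7 β-allyl butenolide; 8 methyllithium; 9 isobutyraldehyde
Product: 11 aldol lactone, via lithium enolate 10 (not isolated)
Conditions: 8 (2 equiv per Cu), CuI, Et2O, −20 °C (gives Me2CuLi); 7, −40 to −20 °C; then 9, −78 °C; AcOH
Reagents that add atoms: none
Why: Cuprate 1,4-addition to the β-substituted butenolide should deliver CH3 anti to the C10 substituent, fixing quaternary C1 with the allyl arm cis to C9, and enolate 10 is trapped by aldol addition to 9 from the less hindered methyl face (tandem conjugate addition–aldol).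

Step 5
Reactants: 11 aldol lactone
Product: 12 diol lactone
Conditions: O3, CH2Cl2/MeOH, −78 °C; then NaBH4, −78 to 0 °C
Reagents that add atoms: ozone, [O-][O+]=O
Why: Ozonolysis of the only alkene with reductive NaBH4 work-up should shorten the allyl group to the C2–C3 hydroxyethyl arm while the lactone and the silyl ether survive.

Step 6
Reactants: 12 diol lactone
Product: 13 iodo alcohol
Conditions: I2, PPh3, imidazole, CH2Cl2, 0 °C
Reagents that add atoms: iodine, [I][I]
Why: Appel-type iodination should convert the primary alcohol selectively, because the secondary carbinol between the isopropyl group and C5 is far more hindered.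

Step 7
Reactants: 13 iodo alcohol
Product: 14 iodo β-keto lactone
Conditions: Dess–Martin periodinane, CH2Cl2, 0 °C to rt
Reagents that add atoms: none
Why: Dess–Martin oxidation of the secondary alcohol should give the β-keto lactone without touching the alkyl iodide; C5 then lies between two carbonyls and epimerises through the enol.

Step 8
Reactants: 14 iodo β-keto lactone
Product: 15 bicyclic hydroxy lactone
Conditions: SmI2 (2.5 equiv), THF, −78 °C to rt; aq. NH4Cl
Reagents that add atoms: none
Why: SmI2 transfers one electron to the ketone of the samarium-chelated β-keto lactone to give a ketyl, a second electron cleaves the C3–I bond, and C3 and C4 are joined (samarium Barbier reaction; the description as an alkylsamarium adding to the ketone leads to the same bond), after which aqueous work-up frees the tertiary alcohol. The closest known reaction type is the SmI2-promoted intramolecular Barbier cyclisation of 2-(iodoalkyl) β-keto esters to 2-hydroxycycloalkanecarboxylates. The cyclopentane closes in the 5-exo mode, C3 attacking the carbonyl carbon while the C=O bond stays outside the new ring. C4 is controlled by the chelate of trivalent samarium between the ketyl oxygen and the lactone carbonyl, which keeps the oxygen on C4 cis to C6 (concave face) and the isopropyl group on the convex face; C5 is controlled by the lactone template, because only the epimer with the acyl group cis to the iodoethyl arm can close to a cis-fused bicyclo[3.3.0] system, and the other epimer is fed in through the enol. The step needs reduction of the ketone/iodide pair in preference to the lactone and the silyl ether and no β-elimination, which the easily reduced chelated 1,3-dicarbonyl unit and the absence of an α-leaving group should secure.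

Step 9
Reactants: 15 bicyclic hydroxy lactone
Product: 16 diol lactone
Conditions: Bu4NF, AcOH, THF, 0 °C to rt
Reagents that add atoms: none
Why: Fluoride cleavage of the silyl ether, buffered with AcOH, should free C9–OH without retro-aldol opening of the β-hydroxy lactone.

Step 10
Reactants: 16 diol lactone
Product: 17 aldehyde lactone
Conditions: Dess–Martin periodinane, CH2Cl2, 0 °C
Reagents that add atoms: none
Why: Dess–Martin oxidation of the primary alcohol should give the aldehyde while the tertiary C4 alcohol is inert.

Step 11
Reactants: 17 aldehyde lactone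
Product: 18 vinyl lactone
Conditions: Ph3PCH3Br, KN(SiMe3)2, THF, 0 °C; then 17, −78 to 0 °C
Reagents that add atoms: methyltriphenylphosphonium bromide, C[P+](c1ccccc1)(c1ccccc1)c1ccccc1.[Br-]
Why: Wittig methylenation with the non-stabilised ylide at low temperature should convert the aldehyde into the C9 vinyl group faster than the ylide can epimerise C10 or attack the lactone.

Step 12
Reactants: 18 vinyl lactone
Product: 19 lactol
Conditions: iBu2AlH, CH2Cl2, −78 °C; aq. potassium sodium tartrate
Reagents that add atoms: none
Why: Low-temperature iBu2AlH reduction should stop at the lactol because the tetrahedral aluminium alkoxide is stable at −78 °C, which brings C6 to the aldehyde oxidation level.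

Step 13
Reactants: 19 lactol; 20 2-methylallylmagnesium chloride
Product: 21 triol diene
Conditions: 20 (excess), THF, −78 to 0 °C; aq. NH4Cl
Reagents that add atoms: none
Why: Grignard addition to the open hydroxy aldehyde should go through the six-membered magnesium chelate between the C4 alkoxide and the C6 carbonyl (Cram chelate model), the nucleophile entering from the chelate face opposite the cyclopentane ring and so setting C6.

Step 14
Reactants: 21 triol diene
Product: 22 bicyclic triol
Conditions: second-generation Grubbs catalyst (5 mol %), CH2Cl2, 40 °C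
Reagents that add atoms: none
Why: Ring-closing metathesis between the C10 vinyl group and the 1,1-disubstituted alkene should close the cycloheptene at C8=C9 with loss of ethylene, and the cis arms on the cyclopentane give the cis-fused hydroazulene.

Step 15
Reactants: 22 bicyclic triol; 23 4-((tert-butyldimethylsilyl)oxy)benzoic acid
Product: 24 C6 aroate
Conditions: 23, DCC, DMAP (cat.), CH2Cl2, 0 °C
Reagents that add atoms: none
Why: Steglich esterification should acylate the C6 hydroxyl, which is less hindered than the C10 hydroxyl (next to quaternary C1 and cis to its methyl group) and far more reactive than the tertiary C4 hydroxyl.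

Step 16
Reactants: 24 C6 aroate; 25 tiglic acid
Product: 27 silyl-protected target, via mixed anhydride 26 (not isolated)
Conditions: 25, 2,4,6-Cl3C6H2COCl, Et3N, toluene, rt; then 24, DMAP, 50 °C
Reagents that add atoms: none
Why: Yamaguchi esterification through mixed anhydride 26 should acylate the hindered allylic C10 hydroxyl with retention at C10 and without change of the E alkene, the tertiary alcohol staying free.

Step 17
Reactants: 27 silyl-protected target
Product: 28 target
Conditions: Bu4NF, AcOH, THF, 0 °C
Reagents that add atoms: none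
Why: Buffered fluoride should remove the aryl silyl ether, which is much more labile than the two carboxylic esters, and release the phenol.

**Compound list**

1 | (S)-5-(hydroxymethyl)furan-2(5H)-one | O=C1C=C[C@@H](CO)O1 | starting material
2 | (S)-5-((tert-butyldiphenylsilyloxy)methyl)furan-2(5H)-one | O=C1C=C[C@@H](CO[Si](c2ccccc2)(c2ccccc2)C(C)(C)C)O1 | intermediate
3 | allylmagnesium bromide | C=CC[Mg]Br | starting material
4 | 4,5-trans-4-allyl-5-((tert-butyldiphenylsilyloxy)methyl)-2-(trimethylsilyloxy)-4,5-dihydrofuran (silyl ketene acetal of 5) | C[Si](C)(C)OC1=C[C@H](CC=C)[C@@H](CO[Si](c2ccccc2)(c2ccccc2)C(C)(C)C)O1 | intermediate (not isolated)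
5 | (4S,5S)-4-allyl-5-((tert-butyldiphenylsilyloxy)methyl)dihydrofuran-2(3H)-one (allyl trans to the silyloxymethyl group) | O=C1C[C@H](CC=C)[C@@H](CO[Si](c2ccccc2)(c2ccccc2)C(C)(C)C)O1 | intermediate
6 | 3-(phenylselanyl) derivative of 5 (PhSe trans to allyl) | O=C1[C@@H]([Se]c2ccccc2)[C@H](CC=C)[C@@H](CO[Si](c3ccccc3)(c3ccccc3)C(C)(C)C)O1 | intermediate (not isolated)
7 | (S)-4-allyl-5-((tert-butyldiphenylsilyloxy)methyl)furan-2(5H)-one | O=C1C=C(CC=C)[C@@H](CO[Si](c2ccccc2)(c2ccccc2)C(C)(C)C)O1 | intermediate
8 | methyllithium | [Li]C | starting material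
9 | isobutyraldehyde (2-methylpropanal) | CC(C)C=O | starting material
10 | lithium enolate of 4-allyl-4-methyl-5-((tert-butyldiphenylsilyloxy)methyl)dihydrofuran-2(3H)-one (CH3 trans, allyl cis to the silyloxymethyl group) | [Li]OC1=C[C@@](C)(CC=C)[C@@H](CO[Si](c2ccccc2)(c2ccccc2)C(C)(C)C)O1 | intermediate (not isolated)
11 | 4-allyl-5-((tert-butyldiphenylsilyloxy)methyl)-3-(1-hydroxy-2-methylpropyl)-4-methyldihydrofuran-2(3H)-one; C1 methyl trans and allyl cis to the C10 silyloxymethyl group, hydroxyalkyl group on the methyl face, carbinol centre open | O=C1[C@H](C(O)C(C)C)[C@@](C)(CC=C)[C@@H](CO[Si](c2ccccc2)(c2ccccc2)C(C)(C)C)O1 | intermediate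
12 | 4-(2-hydroxyethyl) analogue of 11 (diol), same configurations | O=C1[C@H](C(O)C(C)C)[C@@](C)(CCO)[C@@H](CO[Si](c2ccccc2)(c2ccccc2)C(C)(C)C)O1 | intermediate
13 | 4-(2-iodoethyl) analogue of 11 (iodo alcohol), same configurations | O=C1[C@H](C(O)C(C)C)[C@@](C)(CCI)[C@@H](CO[Si](c2ccccc2)(c2ccccc2)C(C)(C)C)O1 | intermediate
14 | 5-((tert-butyldiphenylsilyloxy)methyl)-4-(2-iodoethyl)-3-isobutyryl-4-methyldihydrofuran-2(3H)-one; C1 and C10 as in 11, C5 mobile | O=C1C(C(=O)C(C)C)[C@@](C)(CCI)[C@@H](CO[Si](c2ccccc2)(c2ccccc2)C(C)(C)C)O1 | intermediate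
15 | cis-fused 6-hydroxy-6-isopropyl-3a-methyl-3-((tert-butyldiphenylsilyloxy)methyl)hexahydro-1H-cyclopenta[c]furan-1-one; C4–OH cis to the lactone carbonyl C6 and anti to H5, isopropyl on the face of H5 and the C1 methyl, C9 arm anti to the C1 methyl | O=C1O[C@H](CO[Si](c3ccccc3)(c3ccccc3)C(C)(C)C)[C@]2(C)CC[C@@](O)(C(C)C)[C@H]12 | intermediate
16 | 3-(hydroxymethyl) analogue of 15 (diol) | O=C1O[C@H](CO)[C@]2(C)CC[C@@](O)(C(C)C)[C@H]12 | intermediate
17 | 3-formyl analogue of 15 (aldehyde) | O=C1O[C@H](C=O)[C@]2(C)CC[C@@](O)(C(C)C)[C@H]12 | intermediate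
18 | 3-vinyl analogue of 15 | O=C1O[C@H](C=C)[C@]2(C)CC[C@@](O)(C(C)C)[C@H]12 | intermediate
19 | lactol of 18 (1-hydroxy, anomer mixture) | OC1O[C@H](C=C)[C@]2(C)CC[C@@](O)(C(C)C)[C@H]12 | intermediate
20 | 2-methylallylmagnesium chloride | C=C(C)C[Mg]Cl | starting material
21 | 2-(1-hydroxy-3-methylbut-3-en-1-yl)-3-(1-hydroxyprop-2-en-1-yl)-1-isopropyl-3-methylcyclopentan-1-ol, all centres as in the target | C=C[C@@H](O)[C@]1(C)CC[C@@](O)(C(C)C)[C@@H]1[C@@H](O)CC(C)=C | intermediate
22 | cis-fused 3-isopropyl-6,8a-dimethyl-1,2,3,3a,4,5,8,8a-octahydroazulene-3,4,8-triol (target without both acyl groups; C4–OH α, C6–OH β, C10–OH β) | O[C@@H]1C=C(C)C[C@H](O)[C@@H]2[C@@]1(C)CC[C@@]2(O)C(C)C | intermediate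
23 | 4-((tert-butyldimethylsilyl)oxy)benzoic acid | CC(C)(C)[Si](C)(C)Oc1ccc(C(=O)O)cc1 | starting material
24 | C6 4-((tert-butyldimethylsilyl)oxy)benzoate of 22 | O[C@@H]1C=C(C)C[C@H](OC(=O)c3ccc(O[Si](C)(C)C(C)(C)C)cc3)[C@@H]2[C@@]1(C)CC[C@@]2(O)C(C)C | intermediate
25 | tiglic acid ((E)-2-methylbut-2-enoic acid) | C/C=C(\C)C(=O)O | starting material
26 | tiglic 2,4,6-trichlorobenzoic anhydride | C/C=C(\C)C(=O)OC(=O)c1c(Cl)cc(Cl)cc1Cl | intermediate (not isolated)
27 | C10 tiglate of 24 (target with the phenol as its tert-butyldimethylsilyl ether) | C/C=C(\C)C(=O)O[C@@H]1C=C(C)C[C@H](OC(=O)c3ccc(O[Si](C)(C)C(C)(C)C)cc3)[C@@H]2[C@@]1(C)CC[C@@]2(O)C(C)C | intermediate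
28 | (3R,3aS,4S,8R,8aR)-3-hydroxy-3-isopropyl-6,8a-dimethyl-8-(((E)-2-methylbut-2-enoyl)oxy)-1,2,3,3a,4,5,8,8a-octahydroazulen-4-yl 4-hydroxybenzoate | C/C=C(\C)C(=O)O[C@@H]1C=C(C)C[C@H](OC(=O)c2ccc(O)cc2)[C@@H]2[C@@]1(C)CC[C@@]2(O)C(C)C | target

**Summary and fallbacks**

Total step count: 17. Longest linear sequence: 17 steps (from 1).

Steps most likely to fail:

Step 8. The keto lactone epimer that cannot close may be reduced at the ketone, or lose its iodide by simple reduction with protonation of the alkylsamarium by the acidic C5–H, faster than the two C5 epimers interconvert. The fallback sets out from 11 and comes back at 15; it replaces the Barbier closure by a ketyl–carbonyl pinacol coupling, so that no C–I bond and no alkylsamarium are involved, followed by deoxygenation. Dess–Martin oxidation of 11 should give the allyl β-keto lactone F1. Cleavage of its allyl group with OsO4 (cat.)/NaIO4 and 2,6-lutidine in dioxane/H2O should give the keto aldehyde F2. SmI2 in THF at −78 °C should couple the two carbonyls through the samarium chelate to the cis-fused cis-diol F3. Phenyl chlorothionoformate with pyridine should acylate only the secondary C3 hydroxyl to the thionocarbonate F4. Barton–McCombie reduction with Bu3SnH and azobisisobutyronitrile in toluene at 80 °C should remove the C3 oxygen and give 15.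

Step 13. Chelation control may be lost, giving poor facial selectivity at the C6 carbonyl. The fallback sets out from 18 and comes back at 22; it sets C6 by internal hydride delivery to a ring ketone instead of by carbon–carbon bond formation. Addition of 20 to lactone 18 at −78 °C should stop at the hemiketal F5. Ring-closing metathesis with the second-generation Grubbs catalyst should give the ring ketone F6 (in equilibrium with its oxygen-bridged hemiketal). Me4NBH(OAc)3 in AcOH/MeCN should bind the C4 hydroxyl and deliver hydride to C6 from the face of that hydroxyl, giving 22.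

Step 15. Site selectivity between the C6 and C10 hydroxyls may be poor, with acylation at the wrong hydroxyl or at both. The fallback sets out from 22 and comes back at 27; it reverses the order of the two acylations behind a temporary ring. PhB(OH)2 in toluene with MgSO4 should tie the 1,3-related C4 and C6 hydroxyls into the cyclic phenylboronate F7. Yamaguchi esterification with 25 at the only free hydroxyl should give the tigloyl boronate F8. Exchange with 2,2-dimethylpropane-1,3-diol should release the tigloyl diol F9. Coupling of F9 with 23 (DCC, DMAP) at the only secondary hydroxyl should give 27.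

Further compounds
F1 | step 8 | 4-allyl-5-((tert-butyldiphenylsilyloxy)methyl)-3-isobutyryl-4-methyldihydrofuran-2(3H)-one (allyl β-keto lactone, C5 mobile) | O=C1C(C(=O)C(C)C)[C@@](C)(CC=C)[C@@H](CO[Si](c2ccccc2)(c2ccccc2)C(C)(C)C)O1
F2 | step 8 | keto aldehyde, 4-(2-oxoethyl) analogue of F1 | O=C1C(C(=O)C(C)C)[C@@](C)(CC=O)[C@@H](CO[Si](c2ccccc2)(c2ccccc2)C(C)(C)C)O1
F3 | step 8 | cis-diol, 5-hydroxy derivative of 15 with C3–OH cis to C4–OH | O=C1O[C@H](CO[Si](c3ccccc3)(c3ccccc3)C(C)(C)C)[C@]2(C)C[C@H](O)[C@@](O)(C(C)C)[C@H]12
F4 | step 8 | O-phenyl thionocarbonate of the C3 hydroxyl of F3 | O=C1O[C@H](CO[Si](c3ccccc3)(c3ccccc3)C(C)(C)C)[C@]2(C)C[C@H](OC(=S)Oc4ccccc4)[C@@](O)(C(C)C)[C@H]12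
F5 | step 13 | hemiketal from 18 and 20 (1-hydroxy-1-(2-methylallyl) lactol, anomer mixture) | OC1(CC(C)=C)O[C@H](C=C)[C@]2(C)CC[C@@](O)(C(C)C)[C@H]12
F6 | step 13 | C6 ring ketone, 3,8-dihydroxy-3-isopropyl-6,8a-dimethyl-octahydroazulen-4-one | O[C@@H]1C=C(C)CC(=O)[C@@H]2[C@@]1(C)CC[C@@]2(O)C(C)C
F7 | step 15 | cyclic phenylboronate of 22 across the C4 and C6 oxygens | O[C@@H]1C=C(C)C[C@H](OB3c4ccccc4)[C@@H]2[C@@]1(C)CC[C@@]2(O3)C(C)C
F8 | step 15 | C10 tiglate of F7 | C/C=C(\C)C(=O)O[C@@H]1C=C(C)C[C@H](OB3c4ccccc4)[C@@H]2[C@@]1(C)CC[C@@]2(O3)C(C)C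
F9 | step 15 | C10 tiglate of 22 (C4 and C6 hydroxyls free) | C/C=C(\C)C(=O)O[C@@H]1C=C(C)C[C@H](O)[C@@H]2[C@@]1(C)CC[C@@]2(O)C(C)C
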